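**Plan**

- Retrosynthetic cuts, in order: the C3''=C4'' double bond of the pyran ring on ring B (to an aryl aldehyde on C3' and a 2-aryloxy-2-methylpropanal on O4'); the C3'–CHO bond; O1–C2 of the chroman; the C8–prenyl bond (back to an O-(1,1-dimethylallyl) ether on the future O1); and C3–C4 (enolate benzylation). This leaves a ring B arylacetyl imide and a ring A benzylic bromide, both made from 2,4-dihydroxybenzaldehyde.
- Enabling feature: C3' is the only free arene carbon flanked by two oxygens (O2', O4'), and the pyran carbon C2'' is quaternary (gem-dimethyl). The alkene therefore maps onto two non-enolisable aldehydes held in a six-membered array, and these two electrophilic carbons are united by ketyl coupling on low-valent titanium (intramolecular McMurry reaction).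
- Forward order: fragments 1 and 2 are joined at C3–C4; LiBH4 frees C2 and brings the tether carbon to the alcohol level; a [3,3] shift moves the C5 unit from O1 to C8; Mitsunobu closure gives ring C; formylation at C3' and oxidation give the dialdehyde; reductive coupling closes the pyran ring; fluoride removes both silicon-based groups.
- Stereochemistry: the single stereocentre C3 (S) is set by the (S)-4-benzyloxazolidin-2-one auxiliary in the enolate benzylation and is never a reacting centre afterwards.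

Key step: step 17

Remark: the (3S) configuration is the one encoded in the given SMILES. TIPS = triisopropylsilyl, SEM = 2-(trimethylsilyl)ethoxymethyl. Unprimed locants refer to the chroman, primed ones to ring B, doubly primed ones to the pyran ring.

**Fragment 1 (ring A)**

Step 1
Reactants: 1 2,4-dihydroxybenzaldehyde
Product: 2 2-hydroxy-4-(TIPS-oxy)benzaldehyde
Conditions: i-Pr3SiCl, imidazole, CH2Cl2, 0 °C → rt
Reagents that add atoms: chlorotriisopropylsilane, CC(C)[Si](Cl)(C(C)C)C(C)C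
Why: Selective phenol silylation should occur only at the 4-OH because the 2-OH is held in a hydrogen bond to the formyl group and the chloride is bulky; TIPS is chosen because it does not direct lithiation later.

Step 2
Reactants: 2 2-hydroxy-4-(TIPS-oxy)benzaldehyde
Product: 3 2-(2-methylbut-3-yn-2-yloxy)-4-(TIPS-oxy)benzaldehyde
Conditions: 3-chloro-3-methylbut-1-yne, DBU, CuCl2·2H2O (cat.), MeCN, 0 °C
Reagents that add atoms: 3-chloro-3-methylbut-1-yne, CC(C)(Cl)C#C
Why: Copper-catalysed O-propargylation of the DBU phenoxide with a tertiary propargylic chloride is the standard entry to aryl 1,1-dimethylpropargyl ethers and works best on electron-poor phenols such as this salicylaldehyde.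

Step 3
Reactants: 3 2-(2-methylbut-3-yn-2-yloxy)-4-(TIPS-oxy)benzaldehyde
Product: 4 2-(2-methylbut-3-en-2-yloxy)-4-(TIPS-oxy)benzaldehyde
Conditions: H2 (1 atm), Pd/CaCO3 poisoned with Pb(OAc)2 (Lindlar catalyst), quinoline, EtOAc, rt
Reagents that add atoms: none
Why: Lindlar semihydrogenation should stop at the terminal alkene and spare the aldehyde and silyl ether, giving the aryl 1,1-dimethylallyl ether that serves as phenol protecting group and as latent C8 prenyl group.

Step 4
Reactants: 4 2-(2-methylbut-3-en-2-yloxy)-4-(TIPS-oxy)benzaldehyde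
Product: 5 [2-(2-methylbut-3-en-2-yloxy)-4-(TIPS-oxy)phenyl]methanol
Conditions: NaBH4, MeOH, 0 °C
Reagents that add atoms: none
Why: Borohydride reduction of the aryl aldehyde gives the benzylic alcohol, and no acyl or silyl group sits ortho to it that could migrate.

Step 5
Reactants: 5 [2-(2-methylbut-3-en-2-yloxy)-4-(TIPS-oxy)phenyl]methanol
Product: 6 1-(bromomethyl)-2-(2-methylbut-3-en-2-yloxy)-4-(TIPS-oxy)benzene
Conditions: CBr4, PPh3, 2,6-lutidine, CH2Cl2, 0 °C; crude bromide used at once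
Reagents that add atoms: tetrabromomethane, BrC(Br)(Br)Br
Why: Appel bromination under buffered neutral conditions should convert the electron-rich benzylic alcohol into the bromide without ionising the acid-labile tertiary allyl ether.

**Fragment 2 (ring B)**

Step 6
Reactants: 1 2,4-dihydroxybenzaldehyde
Product: 7 ethyl 2-(4-formyl-3-hydroxyphenoxy)-2-methylpropanoate
Conditions: ethyl 2-bromo-2-methylpropanoate, K2CO3, DMF, 60 °C
Reagents that add atoms: ethyl 2-bromo-2-methylpropanoate, CCOC(=O)C(C)(C)Br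
Why: Williamson etherification with the tertiary alpha-bromo ester should go selectively at the 4-OH, the only non-chelated phenol, and brings in C2'', the gem-dimethyl group and C3'' of the future pyran ring.

Step 7
Reactants: 7 ethyl 2-(4-formyl-3-hydroxyphenoxy)-2-methylpropanoate
Product: 8 ethyl 2-[4-formyl-3-(SEM-oxy)phenoxy]-2-methylpropanoate
Conditions: SEMCl, i-Pr2NEt, CH2Cl2, 0 → 40 °C
Reagents that add atoms: 2-(trimethylsilyl)ethoxymethyl chloride, C[Si](C)(C)CCOCCl
Why: Acetal protection of the chelated phenol installs SEM, which blocks O2' during chroman closure, directs the later lithiation and is fluoride-labile like TIPS.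

Step 8
Reactants: 8 ethyl 2-[4-formyl-3-(SEM-oxy)phenoxy]-2-methylpropanoate
Product: 9 ethyl 2-[4-(2-methoxyethenyl)-3-(SEM-oxy)phenoxy]-2-methylpropanoate (E/Z mixture)
Conditions: Ph3P(CH2OMe)Cl, KN(SiMe3)2, THF, 0 °C
Reagents that add atoms: (methoxymethyl)triphenylphosphonium chloride, [Cl-].COC[P+](c1ccccc1)(c1ccccc1)c1ccccc1
Why: Wittig methoxymethylenation adds the one carbon needed for the arylacetic acid, and the non-stabilised ylide should react with the aldehyde and not with the alpha-quaternary ester.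

Step 9
Reactants: 9 ethyl 2-[4-(2-methoxyethenyl)-3-(SEM-oxy)phenoxy]-2-methylpropanoate
Product: 11 [4-(1-ethoxy-2-methyl-1-oxopropan-2-yl)oxy-2-(SEM-oxy)phenyl]acetic acid, via arylacetaldehyde 10 (not isolated)
Conditions: aq. HCO2H, THF, rt; then NaH2PO4, 2-methylbut-2-ene, NaClO2, t-BuOH/H2O, 0 °C → rt
Reagents that add atoms: water, O; sodium chlorite, [Na+].[O-]Cl=O
Why: Mild acid hydrolysis of the enol ether gives the sensitive arylacetaldehyde, which is oxidised in the same pot by Pinnick oxidation, a method that with an alkene scavenger should spare the electron-rich ring, the SEM ether and the ester.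

Step 10
Reactants: 11 [4-(1-ethoxy-2-methyl-1-oxopropan-2-yl)oxy-2-(SEM-oxy)phenyl]acetic acid
Product: 13 ethyl 2-[4-{2-[(4S)-4-benzyl-2-oxo-1,3-oxazolidin-3-yl]-2-oxoethyl}-3-(SEM-oxy)phenoxy]-2-methylpropanoate, via mixed pivalic anhydride 12 (not isolated)
Conditions: PivCl, Et3N, THF, −20 °C; then LiCl, (S)-4-benzyl-1,3-oxazolidin-2-one, −20 °C → rt
Reagents that add atoms: (S)-4-benzyl-1,3-oxazolidin-2-one, O=C1N[C@@H](Cc2ccccc2)CO1; pivaloyl chloride, CC(C)(C)C(Cl)=O (its atoms stay only in intermediate 12)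
Why: N-Acylation of the Evans auxiliary through the mixed pivalic anhydride with LiCl and Et3N is a standard mild method that avoids strong base next to the ester.

**Union and endgame**

Step 11
Reactants: 13 ethyl 2-[4-{2-[(4S)-4-benzyl-2-oxo-1,3-oxazolidin-3-yl]-2-oxoethyl}-3-(SEM-oxy)phenoxy]-2-methylpropanoate; 6 1-(bromomethyl)-2-(2-methylbut-3-en-2-yloxy)-4-(TIPS-oxy)benzene
Product: 15 ethyl 2-[4-{(2S)-1-[(4S)-4-benzyl-2-oxo-1,3-oxazolidin-3-yl]-3-[2-(2-methylbut-3-en-2-yloxy)-4-(TIPS-oxy)phenyl]-1-oxopropan-2-yl}-3-(SEM-oxy)phenoxy]-2-methylpropanoate, via sodium enolate 14 (not isolated)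
Conditions: NaN(SiMe3)2, THF, −78 °C; then 6, −78 → −40 °C
Reagents that add atoms: sodium bis(trimethylsilyl)amide, [Na+].C[Si](C)(C)[N-][Si](C)(C)C (sodium stays only in intermediate 14)
Why: In this Evans asymmetric alkylation the chelated sodium (Z)-enolate should be benzylated on the face opposite the C4 benzyl group of the (S)-auxiliary, which sets the only stereocentre as (S), the future C3 of the chroman.

Step 12
Reactants: 15 ethyl 2-[4-{(2S)-1-[(4S)-4-benzyl-2-oxo-1,3-oxazolidin-3-yl]-3-[2-(2-methylbut-3-en-2-yloxy)-4-(TIPS-oxy)phenyl]-1-oxopropan-2-yl}-3-(SEM-oxy)phenoxy]-2-methylpropanoate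
Product: 16 (2S)-2-[4-(1-hydroxy-2-methylpropan-2-yl)oxy-2-(SEM-oxy)phenyl]-3-[2-(2-methylbut-3-en-2-yloxy)-4-(TIPS-oxy)phenyl]propan-1-ol
Conditions: LiBH4, MeOH, THF, 0 °C → rt
Reagents that add atoms: none
Why: Reductive cleavage of the imide with LiBH4 should give the primary alcohol without epimerisation and at the same time reduce the activated 2-aryloxy ester, so the future C3'' reaches the alcohol level with no extra step.

Step 13
Reactants: 16 (2S)-2-[4-(1-hydroxy-2-methylpropan-2-yl)oxy-2-(SEM-oxy)phenyl]-3-[2-(2-methylbut-3-en-2-yloxy)-4-(TIPS-oxy)phenyl]propan-1-ol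
Product: 18 (2S)-3-[2-hydroxy-3-(3-methylbut-2-en-1-yl)-4-(TIPS-oxy)phenyl]-2-[4-(1-hydroxy-2-methylpropan-2-yl)oxy-2-(SEM-oxy)phenyl]propan-1-ol, via ortho-dienone 17 (not isolated)
Conditions: degassed xylenes, 135 °C (base-washed glassware)
Reagents that add atoms: none
Why: Aromatic Claisen rearrangement ([3,3]) of the aryl 1,1-dimethylallyl ether into the only free ortho position, followed by tautomerisation of the dienone, should install the C8 prenyl group and free the phenol for ring closure without touching the stereocentre.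

Step 14
Reactants: 18 (2S)-3-[2-hydroxy-3-(3-methylbut-2-en-1-yl)-4-(TIPS-oxy)phenyl]-2-[4-(1-hydroxy-2-methylpropan-2-yl)oxy-2-(SEM-oxy)phenyl]propan-1-ol
Product: 19 2-methyl-2-[4-{(3S)-8-(3-methylbut-2-en-1-yl)-7-(TIPS-oxy)-3,4-dihydro-2H-chromen-3-yl}-3-(SEM-oxy)phenoxy]propan-1-ol
Conditions: PPh3, DIAD, THF, 0 °C → rt
Reagents that add atoms: none
Why: Intramolecular Mitsunobu etherification (6-exo-tet) of the phenol onto the unhindered primary alcohol should close the chroman ring, because the neopentyl-type alcohol cannot be displaced, O2' is blocked as its SEM ether and C3 is not a reacting centre.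

Step 15
Reactants: 19 2-methyl-2-[4-{(3S)-8-(3-methylbut-2-en-1-yl)-7-(TIPS-oxy)-3,4-dihydro-2H-chromen-3-yl}-3-(SEM-oxy)phenoxy]propan-1-ol
Product: 21 6-[(1-hydroxy-2-methylpropan-2-yl)oxy]-3-{(3S)-8-(3-methylbut-2-en-1-yl)-7-(TIPS-oxy)-3,4-dihydro-2H-chromen-3-yl}-2-(SEM-oxy)benzaldehyde, via dilithio species 20 (not isolated)
Conditions: n-BuLi (2.5 equiv), THF, −20 → 0 °C; then DMF, −78 °C → rt; H2O
Reagents that add atoms: N,N-dimethylformamide, CN(C)C=O; n-butyllithium, [Li]CCCC (lithium stays only in intermediate 20)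
Why: In this directed ortho-metalation and formylation, n-BuLi (after forming the alkoxide) should remove the proton at C3', the only position flanked by two oxygens and the only one ortho to a directing group since OTIPS does not direct and C8 is substituted, while the tertiary benzylic C3–H is not kinetically acidic so the stereocentre is safe.

Step 16
Reactants: 21 6-[(1-hydroxy-2-methylpropan-2-yl)oxy]-3-{(3S)-8-(3-methylbut-2-en-1-yl)-7-(TIPS-oxy)-3,4-dihydro-2H-chromen-3-yl}-2-(SEM-oxy)benzaldehyde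
Product: 22 6-[(2-methyl-1-oxopropan-2-yl)oxy]-3-{(3S)-8-(3-methylbut-2-en-1-yl)-7-(TIPS-oxy)-3,4-dihydro-2H-chromen-3-yl}-2-(SEM-oxy)benzaldehyde
Conditions: Dess–Martin periodinane, CH2Cl2, 0 °C → rt
Reagents that add atoms: none
Why: Dess–Martin oxidation of the neopentyl-type primary alcohol should give the non-enolisable 2-aryloxy-2-methylpropanal without over-oxidation, and the conjugated aryl aldehyde has little tendency to close to a seven-membered lactol, so lactone formation should be minor.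

Step 17
Reactants: 22 6-[(2-methyl-1-oxopropan-2-yl)oxy]-3-{(3S)-8-(3-methylbut-2-en-1-yl)-7-(TIPS-oxy)-3,4-dihydro-2H-chromen-3-yl}-2-(SEM-oxy)benzaldehyde
Product: 24 triisopropyl{[(3S)-3-[2,2-dimethyl-5-(SEM-oxy)-2H-chromen-6-yl]-8-(3-methylbut-2-en-1-yl)-3,4-dihydro-2H-chromen-7-yl]oxy}silane, via titanium pinacolate 23 (not isolated)
Conditions: TiCl3(DME)1.5, Zn(Cu), DME, reflux; 22 added slowly by syringe pump
Reagents that add atoms: titanium trichloride, Cl[Ti](Cl)Cl (titanium and chlorine stay only in intermediate 23)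
Why: Low-valent titanium transfers an electron to the more easily reduced aryl aldehyde, the titanium-bound ketyl joins the carbonyl carbon of the tethered aliphatic aldehyde to give the cis-pinacolate 23, and at reflux both C–O bonds are cleaved on titanium to release the C3''=C4'' double bond. The closest known reaction type is the intramolecular McMurry coupling of dicarbonyl compounds to cycloalkenes, including closures of 2-(2-oxoalkoxy)aryl carbonyl compounds to 2H-chromenes and benzofurans. The six-membered pyran ring closes by 6-exo-trig attack of the ketyl carbon on the second carbonyl group, and the ring enforces the cis alkene. No stereocentre is created, since the two carbinol centres of 23 are destroyed in the deoxygenation and C3 of the chroman is remote and untouched. The step needs intramolecular over intermolecular coupling, which the six-membered ring size, the gem-dimethyl group on the tether and the slow addition should secure. It also needs the aryloxy–carbon bond next to the aliphatic aldehyde to survive, which preferential reduction of the conjugated aryl aldehyde and fast ring closure should secure, while the SEM and TIPS ethers and the prenyl alkene are inert to the reagent.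

Step 18
Reactants: 24 triisopropyl{[(3S)-3-[2,2-dimethyl-5-(SEM-oxy)-2H-chromen-6-yl]-8-(3-methylbut-2-en-1-yl)-3,4-dihydro-2H-chromen-7-yl]oxy}silane
Product: 25 6-[(3S)-7-hydroxy-8-(3-methylbut-2-en-1-yl)-3,4-dihydro-2H-chromen-3-yl]-2,2-dimethyl-2H-chromen-5-ol
Conditions: Bu4NF (excess), THF/DMPU, 60 °C; aq. NH4Cl
Reagents that add atoms: none
Why: Fluoride-induced desilylation should cleave the aryl TIPS ether directly and fragment the SEM ether (loss of Me3SiF, ethene and formaldehyde), freeing both phenols under non-acidic conditions that spare the ortho-prenylphenol and the chromene.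

**Compound list**

1 | 2,4-dihydroxybenzaldehyde | O=Cc1ccc(O)cc1O | starting material
2 | 2-hydroxy-4-(TIPS-oxy)benzaldehyde | O=Cc1ccc(O[Si](C(C)C)(C(C)C)C(C)C)cc1O | intermediate
3 | 2-(2-methylbut-3-yn-2-yloxy)-4-(TIPS-oxy)benzaldehyde | O=Cc1ccc(O[Si](C(C)C)(C(C)C)C(C)C)cc1OC(C)(C)C#C | intermediate
4 | 2-(2-methylbut-3-en-2-yloxy)-4-(TIPS-oxy)benzaldehyde | O=Cc1ccc(O[Si](C(C)C)(C(C)C)C(C)C)cc1OC(C)(C)C=C | intermediate
5 | [2-(2-methylbut-3-en-2-yloxy)-4-(TIPS-oxy)phenyl]methanol | OCc1ccc(O[Si](C(C)C)(C(C)C)C(C)C)cc1OC(C)(C)C=C | intermediate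
6 | 1-(bromomethyl)-2-(2-methylbut-3-en-2-yloxy)-4-(TIPS-oxy)benzene | BrCc1ccc(O[Si](C(C)C)(C(C)C)C(C)C)cc1OC(C)(C)C=C | intermediate
7 | ethyl 2-(4-formyl-3-hydroxyphenoxy)-2-methylpropanoate | O=Cc1ccc(OC(C)(C)C(=O)OCC)cc1O | intermediate
8 | ethyl 2-[4-formyl-3-(SEM-oxy)phenoxy]-2-methylpropanoate | O=Cc1ccc(OC(C)(C)C(=O)OCC)cc1OCOCC[Si](C)(C)C | intermediate
9 | ethyl 2-[4-(2-methoxyethenyl)-3-(SEM-oxy)phenoxy]-2-methylpropanoate (E/Z mixture) | COC=Cc1ccc(OC(C)(C)C(=O)OCC)cc1OCOCC[Si](C)(C)C | intermediate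
10 | ethyl 2-methyl-2-[4-(2-oxoethyl)-3-(SEM-oxy)phenoxy]propanoate (arylacetaldehyde, not isolated) | O=CCc1ccc(OC(C)(C)C(=O)OCC)cc1OCOCC[Si](C)(C)C | intermediate
11 | [4-(1-ethoxy-2-methyl-1-oxopropan-2-yl)oxy-2-(SEM-oxy)phenyl]acetic acid | OC(=O)Cc1ccc(OC(C)(C)C(=O)OCC)cc1OCOCC[Si](C)(C)C | intermediate
12 | mixed anhydride of 11 with pivalic acid (not isolated) | CC(C)(C)C(=O)OC(=O)Cc1ccc(OC(C)(C)C(=O)OCC)cc1OCOCC[Si](C)(C)C | intermediate
13 | ethyl 2-[4-{2-[(4S)-4-benzyl-2-oxo-1,3-oxazolidin-3-yl]-2-oxoethyl}-3-(SEM-oxy)phenoxy]-2-methylpropanoate | O=C(Cc1ccc(OC(C)(C)C(=O)OCC)cc1OCOCC[Si](C)(C)C)N1C(=O)OC[C@@H]1Cc1ccccc1 | intermediate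
14 | sodium (Z)-enolate of 13 (not isolated) | [Na+].[O-]/C(N1C(=O)OC[C@@H]1Cc1ccccc1)=C\c1ccc(OC(C)(C)C(=O)OCC)cc1OCOCC[Si](C)(C)C | intermediate
15 | ethyl 2-[4-{(2S)-1-[(4S)-4-benzyl-2-oxo-1,3-oxazolidin-3-yl]-3-[2-(2-methylbut-3-en-2-yloxy)-4-(TIPS-oxy)phenyl]-1-oxopropan-2-yl}-3-(SEM-oxy)phenoxy]-2-methylpropanoate | O=C([C@H](c1ccc(OC(C)(C)C(=O)OCC)cc1OCOCC[Si](C)(C)C)Cc1ccc(O[Si](C(C)C)(C(C)C)C(C)C)cc1OC(C)(C)C=C)N1C(=O)OC[C@@H]1Cc1ccccc1 | intermediate
16 | (2S)-2-[4-(1-hydroxy-2-methylpropan-2-yl)oxy-2-(SEM-oxy)phenyl]-3-[2-(2-methylbut-3-en-2-yloxy)-4-(TIPS-oxy)phenyl]propan-1-ol | OC[C@H](c1ccc(OC(C)(C)CO)cc1OCOCC[Si](C)(C)C)Cc1ccc(O[Si](C(C)C)(C(C)C)C(C)C)cc1OC(C)(C)C=C | intermediate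
17 | 6-(3-methylbut-2-en-1-yl)cyclohexa-2,4-dien-1-one tautomer of 18 (not isolated; ring sp3 centre undefined) | OC[C@H](c1ccc(OC(C)(C)CO)cc1OCOCC[Si](C)(C)C)CC1=CC=C(O[Si](C(C)C)(C(C)C)C(C)C)C(CC=C(C)C)C1=O | intermediate
18 | (2S)-3-[2-hydroxy-3-(3-methylbut-2-en-1-yl)-4-(TIPS-oxy)phenyl]-2-[4-(1-hydroxy-2-methylpropan-2-yl)oxy-2-(SEM-oxy)phenyl]propan-1-ol | OC[C@H](c1ccc(OC(C)(C)CO)cc1OCOCC[Si](C)(C)C)Cc1ccc(O[Si](C(C)C)(C(C)C)C(C)C)c(CC=C(C)C)c1O | intermediate
19 | 2-methyl-2-[4-{(3S)-8-(3-methylbut-2-en-1-yl)-7-(TIPS-oxy)-3,4-dihydro-2H-chromen-3-yl}-3-(SEM-oxy)phenoxy]propan-1-ol | CC(C)=CCc1c(O[Si](C(C)C)(C(C)C)C(C)C)ccc2c1OC[C@H](c1ccc(OC(C)(C)CO)cc1OCOCC[Si](C)(C)C)C2 | intermediate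
20 | C3'-lithiated lithium alkoxide of 19 (not isolated) | CC(C)=CCc1c(O[Si](C(C)C)(C(C)C)C(C)C)ccc2c1OC[C@H](c1ccc(OC(C)(C)CO[Li])c([Li])c1OCOCC[Si](C)(C)C)C2 | intermediate
21 | 6-[(1-hydroxy-2-methylpropan-2-yl)oxy]-3-{(3S)-8-(3-methylbut-2-en-1-yl)-7-(TIPS-oxy)-3,4-dihydro-2H-chromen-3-yl}-2-(SEM-oxy)benzaldehyde | CC(C)=CCc1c(O[Si](C(C)C)(C(C)C)C(C)C)ccc2c1OC[C@H](c1ccc(OC(C)(C)CO)c(C=O)c1OCOCC[Si](C)(C)C)C2 | intermediate
22 | 6-[(2-methyl-1-oxopropan-2-yl)oxy]-3-{(3S)-8-(3-methylbut-2-en-1-yl)-7-(TIPS-oxy)-3,4-dihydro-2H-chromen-3-yl}-2-(SEM-oxy)benzaldehyde | CC(C)=CCc1c(O[Si](C(C)C)(C(C)C)C(C)C)ccc2c1OC[C@H](c1ccc(OC(C)(C)C=O)c(C=O)c1OCOCC[Si](C)(C)C)C2 | intermediate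
23 | titanium 3'',4''-pinacolate of the pyran ring, drawn as its dichlorotitanium diolate (not isolated; carbinol centres undefined) | CC(C)=CCc1c(O[Si](C(C)C)(C(C)C)C(C)C)ccc2c1OC[C@H](c1ccc3c(c1OCOCC[Si](C)(C)C)C1O[Ti](Cl)(Cl)OC1C(C)(C)O3)C2 | intermediate
24 | triisopropyl{[(3S)-3-[2,2-dimethyl-5-(SEM-oxy)-2H-chromen-6-yl]-8-(3-methylbut-2-en-1-yl)-3,4-dihydro-2H-chromen-7-yl]oxy}silane | CC(C)=CCc1c(O[Si](C(C)C)(C(C)C)C(C)C)ccc2c1OC[C@H](c1ccc3c(c1OCOCC[Si](C)(C)C)C=CC(C)(C)O3)C2 | intermediate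
25 | 6-[(3S)-7-hydroxy-8-(3-methylbut-2-en-1-yl)-3,4-dihydro-2H-chromen-3-yl]-2,2-dimethyl-2H-chromen-5-ol | CC(C)=CCc1c(O)ccc2c1OC[C@H](c1ccc3c(c1O)C=CC(C)(C)O3)C2 | target

**Totals**

Total step count: 18. Longest linear sequence: 13 steps (steps 1–5 or 6–10, then 11–18).

**Steps most likely to fail**

1. Step 17 (reductive carbonyl coupling). What may go wrong: reductive cleavage of the aryloxy–carbon bond next to the aliphatic aldehyde, arrest at the pinacol stage, or intermolecular coupling to oligomers. Fallback: the pyran ring would be closed by olefin metathesis instead. Double Wittig methylenation of dialdehyde 22 (Ph3PCH3Br, KN(SiMe3)2, THF, 0 °C) should give the divinyl compound (3S)-3-[4-(2-methylbut-3-en-2-yloxy)-2-(SEM-oxy)-3-vinylphenyl]-8-(3-methylbut-2-en-1-yl)-7-(TIPS-oxy)chroman F1. Ring-closing metathesis with the second-generation Grubbs catalyst RuCl2(=CHPh)(PCy3)(H2IMes) in CH2Cl2 at 40 °C should then expel ethene and return to the route at 24; the trisubstituted prenyl alkene is expected to stay out of the metathesis.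

2. Step 15 (lithiation and formylation at C3'). What may go wrong: incomplete metalation at the hindered site between the two oxygens, or diversion of the base to the allylic/benzylic CH2 of the prenyl group. Fallback: the formyl group would be introduced by phenol-directed electrophilic formylation, setting out from 19. Selective removal of the SEM group (MgBr2·OEt2, Et2O/MeNO2, TIPS ether retained) should give the free phenol 2-[3-hydroxy-4-{(3S)-8-(3-methylbut-2-en-1-yl)-7-(TIPS-oxy)chroman-3-yl}phenoxy]-2-methylpropan-1-ol F2. Casnati–Skattebøl ortho-formylation (MgCl2, Et3N, paraformaldehyde, MeCN, reflux) can only reach C3' because C1' is substituted, and should give the salicylaldehyde 2-hydroxy-6-[(1-hydroxy-2-methylpropan-2-yl)oxy]-3-{(3S)-8-(3-methylbut-2-en-1-yl)-7-(TIPS-oxy)chroman-3-yl}benzaldehyde F3. Re-protection of the phenol (SEMCl, K2CO3, DMF) returns to the route at 21.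

3. Step 13 (Claisen rearrangement). What may go wrong: ionisation of the tertiary allyl ether with loss of isoprene, or migration to the para position instead of the ortho [3,3] shift. Fallback: the prenyl group would be attached intermolecularly, setting out from 16. Cleavage of the allyl ether with Pd(PPh3)4 (zerovalent palladium) and morpholine in THF should give the phenol (2S)-3-[2-hydroxy-4-(TIPS-oxy)phenyl]-2-[4-(1-hydroxy-2-methylpropan-2-yl)oxy-2-(SEM-oxy)phenyl]propan-1-ol F4. Ortho-C-prenylation of its sodium phenoxide (NaH, 1 equiv, prenyl bromide, toluene) at the only free ortho position returns to the route at 18.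

Further compounds
F1 | step 17 | (3S)-3-[4-(2-methylbut-3-en-2-yloxy)-2-(SEM-oxy)-3-vinylphenyl]-8-(3-methylbut-2-en-1-yl)-7-(TIPS-oxy)chroman | CC(C)=CCc1c(O[Si](C(C)C)(C(C)C)C(C)C)ccc2c1OC[C@H](c1ccc(OC(C)(C)C=C)c(C=C)c1OCOCC[Si](C)(C)C)C2
F2 | step 15 | 2-[3-hydroxy-4-{(3S)-8-(3-methylbut-2-en-1-yl)-7-(TIPS-oxy)chroman-3-yl}phenoxy]-2-methylpropan-1-ol | CC(C)=CCc1c(O[Si](C(C)C)(C(C)C)C(C)C)ccc2c1OC[C@H](c1ccc(OC(C)(C)CO)cc1O)C2
F3 | step 15 | 2-hydroxy-6-[(1-hydroxy-2-methylpropan-2-yl)oxy]-3-{(3S)-8-(3-methylbut-2-en-1-yl)-7-(TIPS-oxy)chroman-3-yl}benzaldehyde | CC(C)=CCc1c(O[Si](C(C)C)(C(C)C)C(C)C)ccc2c1OC[C@H](c1ccc(OC(C)(C)CO)c(C=O)c1O)C2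
F4 | step 13 | (2S)-3-[2-hydroxy-4-(TIPS-oxy)phenyl]-2-[4-(1-hydroxy-2-methylpropan-2-yl)oxy-2-(SEM-oxy)phenyl]propan-1-ol | OC[C@H](c1ccc(OC(C)(C)CO)cc1OCOCC[Si](C)(C)C)Cc1ccc(O[Si](C(C)C)(C(C)C)C(C)C)cc1O
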